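**Retrosynthetic overview**
- The target is reached by hydrogenolysis of its ring A di-O-benzyl ether.
- Key C–C disconnection: the ring B aryl–C(=O) bond, cut into the hindered A–B aryl bromide and methyl orsellinate 4-O-formate. Under palladium catalysis the formate serves as an aryloxycarbonyl anion equivalent (formyl carbon with reversed polarity), so the B–C depside C–O link arrives with it.
- The A–B ester is made by O-acylation of the ring B bromophenol with 2,4-bis(benzyloxy)-6-methylbenzoic acid through its mixed trifluoroacetic anhydride.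
- Building blocks: methyl orsellinate (ring A by benzylation and saponification; ring C by formylation) and 2-bromo-3-methylanisole (ring B by C–H borylation/oxidation).
- No ring is constructed: rings A, B and C are bought as benzene rings and joined A to B, then AB to C.

Assumption: the target has no stereocentre and is achiral, so the single-enantiomer requirement is met by the constitution alone.

**Step 1**
Reactants: 1 methyl orsellinate (methyl 2,4-dihydroxy-6-methylbenzoate)
Product: 2 methyl 2,4-bis(benzyloxy)-6-methylbenzoate
Conditions: BnBr (2.5 equiv), K2CO3 (3 equiv), DMF, 70 °C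
Reagents that add atoms: benzyl bromide, BrCc1ccccc1
Why: Williamson ether synthesis: with excess BnBr and K2CO3 in warm DMF both phenoxides, including the hydrogen-bonded 2-OH, are O-benzylated, giving ethers that survive hydroxide, TFA at rt, amine base and palladium catalysis and are removed at the end by hydrogenolysis.

**Step 2**
Reactants: 2 methyl 2,4-bis(benzyloxy)-6-methylbenzoate
Product: 3 2,4-bis(benzyloxy)-6-methylbenzoic acid
Conditions: KOH (6 equiv), DMSO/H2O (5:1), 90 °C; then aq HCl to pH 2, 0 °C
Reagents that add atoms: potassium hydroxide, [K+].[OH-]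
Why: Saponification of a hindered ester: hydroxide in hot aqueous DMSO cleaves the di-ortho-substituted methyl ester while the benzyl ethers are inert to base, and cold acidification frees the acid without decarboxylation.

**Step 3**
Reactants: 4 2-bromo-1-methoxy-3-methylbenzene (2-bromo-3-methylanisole)
Product: 6 4-bromo-3-methoxy-5-methylphenol, via aryl pinacol boronate 5 (not isolated)
Conditions: [Ir(OMe)(cod)]2 (1.5 mol%), dtbpy (3 mol%), HBpin (1.5 equiv), THF, 60 °C; evaporate; then KHSO5 (as the triple salt 2KHSO5·KHSO4·K2SO4, 1.1 equiv), acetone/H2O, rt, 15 min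
Reagents that add atoms: pinacolborane, CC1(C)OBOC1(C)C (its boryl group is carried by 5 only); potassium peroxymonosulfate, [K+].[O-]S(=O)(=O)OO (source of the phenol oxygen)
Why: One-pot iridium-catalysed C–H borylation/oxidation: borylation is sterically controlled and takes the only ring C–H without an ortho substituent (para to bromine, with the C–Br bond tolerated), and KHSO5 then converts the C–B bond of 5 into C–OH at the same carbon, so the ring B substitution pattern is fixed without relying on directing effects.

**Step 4**
Reactants: 3 2,4-bis(benzyloxy)-6-methylbenzoic acid; 6 4-bromo-3-methoxy-5-methylphenol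
Product: 8 4-bromo-3-methoxy-5-methylphenyl 2,4-bis(benzyloxy)-6-methylbenzoate, via mixed trifluoroacetic anhydride 7 (not isolated)
Conditions: TFAA (2.5 equiv), toluene, 0 °C to rt, 3 h
Reagents that add atoms: trifluoroacetic anhydride, O=C(OC(=O)C(F)(F)F)C(F)(F)F (its trifluoroacetyl group is carried by 7 only)
Why: Depside esterification through a mixed trifluoroacetic anhydride: TFAA turns the hindered, electron-rich acid 3 into mixed anhydride 7, which transfers its aroyl group to the phenol oxygen of 6, a method that works for di-ortho-substituted orsellinic acids and leaves the C–Br bond and the benzyl ethers untouched.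

**Step 5**
Reactants: 1 methyl orsellinate (methyl 2,4-dihydroxy-6-methylbenzoate)
Product: 9 methyl 4-(formyloxy)-2-hydroxy-6-methylbenzoate
Conditions: HCO2H/Ac2O (premixed, 60 °C, 1 h; 1.2 equiv of the mixed anhydride), NaOAc (0.2 equiv), THF, 0 °C to rt; non-aqueous work-up
Reagents that add atoms: formic acid, OC=O (used as acetic formic anhydride, CC(=O)OC=O, made in the flask from it and acetic anhydride)
Why: Selective O-formylation with a mixed anhydride: the 2-OH is locked in a hydrogen bond to the ester carbonyl, so the unhindered formyl carbonyl of acetic formic anhydride is attacked only by the free 4-OH, giving an aryl formate that stores the ring C phenol together with one carbonyl carbon.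

**Step 6**
Reactants: 8 4-bromo-3-methoxy-5-methylphenyl 2,4-bis(benzyloxy)-6-methylbenzoate; 9 methyl 4-(formyloxy)-2-hydroxy-6-methylbenzoate (1.5 equiv)
Product: 12 methyl 4-[(4-{[2,4-bis(benzyloxy)-6-methylbenzoyl]oxy}-2-methoxy-6-methylbenzoyl)oxy]-2-hydroxy-6-methylbenzoate, via carbon monoxide 10 (not isolated), via methyl orsellinate triethylammonium phenoxide 11 (not isolated)
Conditions: Pd(OAc)2 (5 mol%), P(t-Bu)3·HBF4 (20 mol%), NEt3 (2.5 equiv), MeCN/toluene, 80 °C, closed vessel, 9 added over 3 h
Reagents that add atoms: triethylamine, CCN(CC)CC (carried by 11 only, as its ammonium ion)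
Why: Palladium-catalysed aryloxycarbonylation of an aryl bromide with an aryl formate (carbonylative esterification without CO gas): formate 9 acts as an aryloxycarbonyl anion equivalent whose normally electrophilic formyl carbon is joined to the electrophilic C–Br carbon of 8, because NEt3 unmasks it to carbon monoxide 10 and phenoxide 11, zerovalent palladium carrying the bulky electron-rich P(t-Bu)3 inserts into the hindered C–Br bond, CO insertion gives the aroyl palladium species and the 4-phenoxide (not the chelated 2-OH) closes the second depside ester, while slow addition of 9 keeps the CO level low and the di-ortho-substituted A–B ester resists transesterification by this weakly nucleophilic phenoxide.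

**Step 7**
Reactants: 12 methyl 4-[(4-{[2,4-bis(benzyloxy)-6-methylbenzoyl]oxy}-2-methoxy-6-methylbenzoyl)oxy]-2-hydroxy-6-methylbenzoate
Product: 13 methyl 4-[(4-{[2,4-dihydroxy-6-methylbenzoyl]oxy}-2-methoxy-6-methylbenzoyl)oxy]-2-hydroxy-6-methylbenzoate (CNP0563156.0)
Conditions: H2 (1 atm), 10% Pd/C, EtOAc/THF, rt
Reagents that add atoms: none
Why: Catalytic hydrogenolysis of benzyl ethers: both O–CH2Ph bonds are cleaved on Pd/C under 1 atm of H2 in a non-nucleophilic solvent, conditions under which the three ester groups and the aryl methyl ether are inert, and there is no stereocentre to set.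

**Compound list**
1 | methyl orsellinate (methyl 2,4-dihydroxy-6-methylbenzoate) | COC(=O)c1c(C)cc(O)cc1O | starting material
2 | methyl 2,4-bis(benzyloxy)-6-methylbenzoate | COC(=O)c1c(C)cc(OCc2ccccc2)cc1OCc1ccccc1 | intermediate
3 | 2,4-bis(benzyloxy)-6-methylbenzoic acid | Cc1cc(OCc2ccccc2)cc(OCc2ccccc2)c1C(=O)O | intermediate
4 | 2-bromo-1-methoxy-3-methylbenzene | COc1cccc(C)c1Br | starting material
5 | 2-(4-bromo-3-methoxy-5-methylphenyl)-4,4,5,5-tetramethyl-1,3,2-dioxaborolane | COc1cc(B2OC(C)(C)C(C)(C)O2)cc(C)c1Br | intermediate
6 | 4-bromo-3-methoxy-5-methylphenol | COc1cc(O)cc(C)c1Br | intermediate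
7 | 2,4-bis(benzyloxy)-6-methylbenzoic trifluoroacetic anhydride | Cc1cc(OCc2ccccc2)cc(OCc2ccccc2)c1C(=O)OC(=O)C(F)(F)F | intermediate
8 | 4-bromo-3-methoxy-5-methylphenyl 2,4-bis(benzyloxy)-6-methylbenzoate | Cc1cc(OCc2ccccc2)cc(OCc2ccccc2)c1C(=O)Oc1cc(C)c(Br)c(OC)c1 | intermediate
9 | methyl 4-(formyloxy)-2-hydroxy-6-methylbenzoate | COC(=O)c1c(C)cc(OC=O)cc1O | intermediate
10 | carbon monoxide | [C-]#[O+] | intermediate
11 | triethylammonium 3-hydroxy-4-(methoxycarbonyl)-5-methylphenolate | CC[NH+](CC)CC.COC(=O)c1c(C)cc([O-])cc1O | intermediate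
12 | methyl 4-[(4-{[2,4-bis(benzyloxy)-6-methylbenzoyl]oxy}-2-methoxy-6-methylbenzoyl)oxy]-2-hydroxy-6-methylbenzoate | COC(=O)c1c(C)cc(OC(=O)c2c(C)cc(OC(=O)c3c(C)cc(OCc4ccccc4)cc3OCc5ccccc5)cc2OC)cc1O | intermediate
13 | methyl 4-[(4-{[2,4-dihydroxy-6-methylbenzoyl]oxy}-2-methoxy-6-methylbenzoyl)oxy]-2-hydroxy-6-methylbenzoate | COC(=O)c1c(C)cc(OC(=O)c2c(C)cc(OC(=O)c3c(C)cc(O)cc3O)cc2OC)cc1O | target

**Step count**
Total steps: 7. Longest linear sequence: 5 steps (steps 1, 2, 4, 6, 7 from methyl orsellinate).

**Steps most likely to fail, with fallbacks**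

Step 6 is the riskiest. Oxidative addition into the di-ortho-substituted, electron-rich bromide 8 may stall, and the liberated phenoxide may scramble the A–B ester. The fallback inverts the polarity of the ring B carboxyl bond and reorders the assembly; it sets out from 6 and comes back at 12. Phenol 6 is benzylated (BnBr, K2CO3, DMF) to 5-(benzyloxy)-2-bromo-1-methoxy-3-methylbenzene F1. Bromine–lithium exchange (n-BuLi, THF, −78 °C) gives [4-(benzyloxy)-2-methoxy-6-methylphenyl]lithium F2, which is quenched with CO2 and acidified to 4-(benzyloxy)-2-methoxy-6-methylbenzoic acid F3. TFAA in toluene converts F3 into 4-(benzyloxy)-2-methoxy-6-methylbenzoic trifluoroacetic anhydride F4, which acylates the free 4-OH of 1 to give methyl 4-{[4-(benzyloxy)-2-methoxy-6-methylbenzoyl]oxy}-2-hydroxy-6-methylbenzoate F5. Hydrogenolysis (H2, 10% Pd/C, EtOAc) frees methyl 2-hydroxy-4-[(4-hydroxy-2-methoxy-6-methylbenzoyl)oxy]-6-methylbenzoate F6. F6 is then acylated at its only non-chelated hydroxyl by acid 3 through mixed anhydride 7 (TFAA, toluene, rt) to give 12.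

Step 5 is the second risk. The electron-poor aryl formate 9 is hydrolytically labile and may not survive isolation, or may be contaminated with the bis-formate. The fallback sets out from 1 and comes back at 12. It skips the formate: bromide 8 is carbonylated with CO gas (1 atm, balloon) in the presence of free 1 (Pd(OAc)2, P(t-Bu)3·HBF4, NEt3, toluene, 90 °C), so that the 4-OH of 1 traps the aroyl palladium species. This makes no new compound (F0).

Step 4 is the third risk. Under the acidic TFAA conditions the activated ring of 6 may be C-acylated, or a benzyl ether may be lost. The fallback replaces the acid-mediated acyl transfer by a base-mediated one; it sets out from 3 and comes back at 8. Acid 3 is converted by oxalyl chloride (cat. DMF, CH2Cl2, 0 °C to rt) into 2,4-bis(benzyloxy)-6-methylbenzoyl chloride F7, which is coupled with phenol 6 (NEt3, DMAP, CH2Cl2, rt) to give 8.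

**Further compounds**
F1 | step 6 | 5-(benzyloxy)-2-bromo-1-methoxy-3-methylbenzene | COc1cc(OCc2ccccc2)cc(C)c1Br
F2 | step 6 | [4-(benzyloxy)-2-methoxy-6-methylphenyl]lithium | [Li]c1c(C)cc(OCc2ccccc2)cc1OC
F3 | step 6 | 4-(benzyloxy)-2-methoxy-6-methylbenzoic acid | COc1cc(OCc2ccccc2)cc(C)c1C(=O)O
F4 | step 6 | 4-(benzyloxy)-2-methoxy-6-methylbenzoic trifluoroacetic anhydride | COc1cc(OCc2ccccc2)cc(C)c1C(=O)OC(=O)C(F)(F)F
F5 | step 6 | methyl 4-{[4-(benzyloxy)-2-methoxy-6-methylbenzoyl]oxy}-2-hydroxy-6-methylbenzoate | COC(=O)c1c(C)cc(OC(=O)c2c(C)cc(OCc3ccccc3)cc2OC)cc1O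
F6 | step 6 | methyl 2-hydroxy-4-[(4-hydroxy-2-methoxy-6-methylbenzoyl)oxy]-6-methylbenzoate | COC(=O)c1c(C)cc(OC(=O)c2c(C)cc(O)cc2OC)cc1O
F0 | step 5 | none | none
F7 | step 4 | 2,4-bis(benzyloxy)-6-methylbenzoyl chloride | Cc1cc(OCc2ccccc2)cc(OCc2ccccc2)c1C(=O)Cl
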